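**Plan**

- Core numbering used below (2,7-dioxabicyclo[3.2.1]octan-3-one): C1 acetal carbon, O2–C3(=O)–C4 lactone bridge, C5, C6 (bears CO2Me), O7, C8 (bears the decalin). Retrosynthetic cuts, in order: lactone bond O2–C1; the two oxolane bonds O7–C6 and C5–C8 together; the quaternary-carbon–CH2 bond of the side chain; ring B of the decalin by Diels–Alder.
- Enabling feature: O7 and C8 both sit on the acetal carbon C1, so O7–C1–C8 is an aldehyde with its α-carbon (enamine carbon C8, hemiacetal oxygen O7). C5 and C6 are the β- and α-carbons of the C6 ester, so an α-bromo enoate takes carbon at C5 and then oxygen at C6, a formal (3+2) annulation.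
- Forward order: ring A is bought; ring B by Diels–Alder; quaternary centre by hydrogen-atom-transfer Giese addition; ring-fusion alkene via the enol triflate; aldehyde; oxolane (key step); lactone opened to the methyl ester; side chain oxidised; bridging lactone closed last.
- Stereochemistry: endo Diels–Alder under a chiral Lewis acid (three decalin centres); radical addition on the convex face anti to the neighbouring methyl (quaternary centre); chiral enamine and synclinal transition state (C8, C5); thermodynamic epimerisation (C6); bridge geometry (C1).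

Key step: step 7

Assumption: the sense of induction of the oxazaborolidinium catalyst (step 1) and of (R)-2-(methoxymethyl)pyrrolidine (step 7) is taken from the usual face-shielding models; if either proves opposite, its antipode is used.

**Route**

Step 1
Reactants: 1 4,4-dimethylcyclohex-2-en-1-one; 2 (3E)-3-methylpenta-1,3-diene
Product: 3 (4aR,8R,8aS)-4,4,7,8-tetramethyl-3,4,4a,5,8,8a-hexahydronaphthalen-1(2H)-one
Conditions: (S)-1-(2-methylphenyl)-3,3-diphenyltetrahydro-1H,3H-pyrrolo[1,2-c][1,3,2]oxazaborole protonated with HN(SO2CF3)2 (20 mol %), CH2Cl2, −78 → −20 °C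
Reagents that add atoms: none
Why: Lewis-acid-catalysed Diels–Alder reaction in which the unhindered CH2 terminus of the diene bonds to the hindered enone β-carbon (ortho orientation), endo addition places H-4a, H-8a and H-8 cis, and the chiral boron cation shields one enone face to fix the absolute sense.

Step 2
Reactants: 3 (4aR,8R,8aS)-4,4,7,8-tetramethyl-3,4,4a,5,8,8a-hexahydronaphthalen-1(2H)-one; 4 phenyl vinyl sulfone
Product: 5 (4aR,7S,8R,8aS)-4,4,7,8-tetramethyl-7-[2-(phenylsulfonyl)ethyl]-3,4,4a,5,6,7,8,8a-octahydronaphthalen-1(2H)-one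
Conditions: Fe(acac)3, PhSiH3, EtOH–ethylene glycol, 60 °C
Reagents that add atoms: none
Why: Iron-hydride hydrogen-atom-transfer Giese addition, in which Markovnikov H-atom transfer gives the tertiary C7 radical that adds to the vinyl sulfone on the convex face, anti to the C8 methyl and to cis-fused ring A, so the quaternary centre forms with the two methyls cis.

Step 3
Reactants: 5 (4aR,7S,8R,8aS)-4,4,7,8-tetramethyl-7-[2-(phenylsulfonyl)ethyl]-3,4,4a,5,6,7,8,8a-octahydronaphthalen-1(2H)-one
Product: 6 (4aS,7S,8S)-4,4,7,8-tetramethyl-7-[2-(phenylsulfonyl)ethyl]-2,3,4,4a,5,6,7,8-octahydronaphthalen-1-yl trifluoromethanesulfonate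
Conditions: Tf2O, 2,6-di-tert-butyl-4-methylpyridine, CH2Cl2, 0 °C → rt
Reagents that add atoms: trifluoromethanesulfonic anhydride (O=S(=O)(OS(=O)(=O)C(F)(F)F)C(F)(F)F)
Why: Enol triflate formation under equilibrating conditions with a hindered pyridine favours the more substituted enol, which places the double bond between C1 and the ring-fusion carbon C8a.

Step 4
Reactants: 6 (4aS,7S,8S)-4,4,7,8-tetramethyl-7-[2-(phenylsulfonyl)ethyl]-2,3,4,4a,5,6,7,8-octahydronaphthalen-1-yl trifluoromethanesulfonate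
Product: 7 {2-[(1S,2S,4aS)-1,2,5,5-tetramethyl-1,2,3,4,4a,5,6,7-octahydronaphthalen-2-yl]ethanesulfonyl}benzene
Conditions: Pd(OAc)2 (cat.), PPh3, HCO2H, n-Bu3N, DMF, 60 °C
Reagents that add atoms: none
Why: Palladium-catalysed formate reduction of the enol triflate replaces the triflate by hydrogen and leaves the trisubstituted ring-fusion alkene where the triflate fixed it.

Step 5
Reactants: 7 {2-[(1S,2S,4aS)-1,2,5,5-tetramethyl-1,2,3,4,4a,5,6,7-octahydronaphthalen-2-yl]ethanesulfonyl}benzene
Product: 9 2-[(1S,2S,4aS)-1,2,5,5-tetramethyl-1,2,3,4,4a,5,6,7-octahydronaphthalen-2-yl]acetaldehyde, via silyloxy sulfone 8 (not isolated)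
Conditions: n-BuLi, THF, −78 °C; Me3SiOOSiMe3, −78 → 0 °C; aq. NH4Cl
Reagents that add atoms: bis(trimethylsilyl) peroxide (C[Si](C)(C)OO[Si](C)(C)C)
Why: Oxidative desulfonylation, in which the α-sulfonyl carbanion is oxygenated by the silyl peroxide and the α-silyloxy sulfone collapses with loss of sulfinate to the aldehyde without touching a stereocentre.

Step 6
Reactants: 10 5,6-dihydro-2H-pyran-2-one
Product: 12 3-bromo-5,6-dihydro-2H-pyran-2-one, via dibromide 11 (not isolated)
Conditions: Br2, CH2Cl2, 0 °C; then Et3N, 0 °C → rt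
Reagents that add atoms: bromine (BrBr)
Why: Bromine addition to the enoate followed by base-induced loss of HBr through the acidic α-hydrogen gives the α-bromo enoate.

Step 7
Reactants: 9 2-[(1S,2S,4aS)-1,2,5,5-tetramethyl-1,2,3,4,4a,5,6,7-octahydronaphthalen-2-yl]acetaldehyde; 12 3-bromo-5,6-dihydro-2H-pyran-2-one
Product: 15 (3R,3aR,7aS)-2-methoxy-3-[(1S,2R,4aS)-1,2,5,5-tetramethyl-1,2,3,4,4a,5,6,7-octahydronaphthalen-2-yl]hexahydro-7H-furo[2,3-c]pyran-7-one (anomeric mixture at C2), via enamine 13 (not isolated), via Michael adduct 14 (not isolated)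
Conditions: (R)-2-(methoxymethyl)pyrrolidine (1 equiv), 4 Å molecular sieves, MeCN, rt; 12, 45 °C; then MeOH, H2O (1 equiv), Ag2CO3, rt
Reagents that add atoms: methanol (CO); water (O)
Why: Proposed new method: a formal (3+2) annulation in which aldehyde 9 supplies the O–C–C unit and bromo lactone 12 the two-carbon bis-electrophile; the (E)-enamine 13 attacks C4 of 12 by conjugate addition (the bromine is vinylic, so no SN2 or cyclopropane-forming step can come first), water and methanol release aldehyde 14 as its methyl hemiacetal, and the hemiacetal hydroxyl then displaces the now sp3 α-bromo-lactone bromide with silver assistance. The closest known reaction types are the Stork enamine Michael addition to α,β-unsaturated esters and the Michael/O-alkylation annulation of 1,3-dicarbonyl compounds with α-bromo acceptors (interrupted Feist–Bénary type); the new element is that a plain aldehyde serves as the C,O-bis-nucleophile through its hemiacetal. The oxolane closes 5-exo-tet with inversion at the bromide carbon and can only be cis-fused to the six-membered lactone, so the bromide epimer that cannot cyclise is drained through its enol. The carbon bearing the decalin is set by the methoxymethyl arm of the pyrrolidine, which blocks one face of the enamine, and the adjacent ring-fusion carbon by the synclinal open transition state (lactone carbonyl near nitrogen, decalin anti to the acceptor double bond), which for this (Z)-configured cyclic acceptor gives the 3,3a-cis relation needed. The acetal carbon forms as an anomeric mixture that is erased in step 10, and the ester-bearing carbon is corrected in step 8. The step needs carbon-before-oxygen bond formation at the β- and then the α-carbon, which the vinylic bromide and the late addition of the silver salt secure.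

Step 8
Reactants: 15 (3R,3aR,7aS)-2-methoxy-3-[(1S,2R,4aS)-1,2,5,5-tetramethyl-1,2,3,4,4a,5,6,7-octahydronaphthalen-2-yl]hexahydro-7H-furo[2,3-c]pyran-7-one
Product: 17 methyl (2R,3R,4R)-3-(2-hydroxyethyl)-5-methoxy-4-[(1S,2R,4aS)-1,2,5,5-tetramethyl-1,2,3,4,4a,5,6,7-octahydronaphthalen-2-yl]oxolane-2-carboxylate, via cis hydroxy ester 16 (not isolated)
Conditions: NaOMe (cat.), MeOH, 0 → 50 °C
Reagents that add atoms: methanol (CO)
Why: Methoxide-catalysed methanolysis opens the δ-lactone to the methyl ester and primary alcohol, and reversible enolisation of the α-alkoxy ester epimerises C2 to the favoured 2,3-trans isomer, which cannot relactonise.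

Step 9
Reactants: 17 methyl (2R,3R,4R)-3-(2-hydroxyethyl)-5-methoxy-4-[(1S,2R,4aS)-1,2,5,5-tetramethyl-1,2,3,4,4a,5,6,7-octahydronaphthalen-2-yl]oxolane-2-carboxylate
Product: 19 2-{(2R,3R,4R)-5-methoxy-2-(methoxycarbonyl)-4-[(1S,2R,4aS)-1,2,5,5-tetramethyl-1,2,3,4,4a,5,6,7-octahydronaphthalen-2-yl]oxolan-3-yl}acetic acid, via aldehyde 18 (not isolated)
Conditions: 2,2,6,6-tetramethylpiperidin-1-oxyl (cat.), PhI(OAc)2, MeCN–pH 7 phosphate buffer, 0 °C → rt
Reagents that add atoms: water (O)
Why: Nitroxyl-catalysed oxidation with PhI(OAc)2 takes the primary alcohol through the aldehyde hydrate to the carboxylic acid under near-neutral conditions that spare the methyl acetal and the trisubstituted alkene.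

Step 10
Reactants: 19 2-{(2R,3R,4R)-5-methoxy-2-(methoxycarbonyl)-4-[(1S,2R,4aS)-1,2,5,5-tetramethyl-1,2,3,4,4a,5,6,7-octahydronaphthalen-2-yl]oxolan-3-yl}acetic acid
Product: 20 methyl (1S,5R,6R,8R)-3-oxo-8-[(1S,2R,4aS)-1,2,5,5-tetramethyl-1,2,3,4,4a,5,6,7-octahydronaphthalen-2-yl]-2,7-dioxabicyclo[3.2.1]octane-6-carboxylate
Conditions: camphorsulfonic acid (cat.), 4 Å molecular sieves, CH2Cl2, rt
Reagents that add atoms: none
Why: Acid-catalysed transacetalisation, in which the oxocarbenium ion formed by loss of methanol is trapped by the carboxylic acid on the face that carries the CH2CO2H chain, closing the lactone bridge and fixing the acetal carbon as the only bridged epimer that geometry allows.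

**Compound list**

1 | 4,4-dimethylcyclohex-2-en-1-one | CC1(C)CCC(=O)C=C1 | starting material
2 | (3E)-3-methylpenta-1,3-diene | C=C/C(C)=C/C | starting material
3 | (4aR,8R,8aS)-4,4,7,8-tetramethyl-3,4,4a,5,8,8a-hexahydronaphthalen-1(2H)-one (cis-fused; H-4a, H-8, H-8a on one face) | CC1=CC[C@@H]2[C@@H](C(=O)CCC2(C)C)[C@H]1C | intermediate
4 | phenyl vinyl sulfone | C=CS(=O)(=O)c1ccccc1 | starting material
5 | (4aR,7S,8R,8aS)-4,4,7,8-tetramethyl-7-[2-(phenylsulfonyl)ethyl]-3,4,4a,5,6,7,8,8a-octahydronaphthalen-1(2H)-one | O=S(=O)(c1ccccc1)CC[C@]1(C)CC[C@@H]2[C@@H](C(=O)CCC2(C)C)[C@H]1C | intermediate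
6 | (4aS,7S,8S)-4,4,7,8-tetramethyl-7-[2-(phenylsulfonyl)ethyl]-2,3,4,4a,5,6,7,8-octahydronaphthalen-1-yl trifluoromethanesulfonate | O=S(=O)(c1ccccc1)CC[C@]1(C)CC[C@@H]2C(=C(OS(=O)(=O)C(F)(F)F)CCC2(C)C)[C@H]1C | intermediate
7 | {2-[(1S,2S,4aS)-1,2,5,5-tetramethyl-1,2,3,4,4a,5,6,7-octahydronaphthalen-2-yl]ethanesulfonyl}benzene | O=S(=O)(c1ccccc1)CC[C@]1(C)CC[C@@H]2C(=CCCC2(C)C)[C@H]1C | intermediate
8 | trimethyl{1-(phenylsulfonyl)-2-[(1S,2S,4aS)-1,2,5,5-tetramethyl-1,2,3,4,4a,5,6,7-octahydronaphthalen-2-yl]ethoxy}silane (not isolated; epimers at the carbinol carbon) | C[Si](C)(C)OC(C[C@]1(C)CC[C@@H]2C(=CCCC2(C)C)[C@H]1C)S(=O)(=O)c1ccccc1 | intermediate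
9 | 2-[(1S,2S,4aS)-1,2,5,5-tetramethyl-1,2,3,4,4a,5,6,7-octahydronaphthalen-2-yl]acetaldehyde | O=CC[C@]1(C)CC[C@@H]2C(=CCCC2(C)C)[C@H]1C | intermediate
10 | 5,6-dihydro-2H-pyran-2-one | O=C1OCCC=C1 | starting material
11 | 3,4-dibromooxan-2-one (not isolated) | O=C1OCCC(Br)C1Br | intermediate
12 | 3-bromo-5,6-dihydro-2H-pyran-2-one | O=C1OCCC=C1Br | intermediate
13 | (2R)-2-(methoxymethyl)-1-{(E)-2-[(1S,2R,4aS)-1,2,5,5-tetramethyl-1,2,3,4,4a,5,6,7-octahydronaphthalen-2-yl]ethenyl}pyrrolidine (not isolated) | COC[C@H]1CCCN1/C=C/[C@]2(C)CC[C@@H]3C(=CCCC3(C)C)[C@H]2C | intermediate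
14 | (2R)-2-[(4R)-3-bromo-2-oxooxan-4-yl]-2-[(1S,2R,4aS)-1,2,5,5-tetramethyl-1,2,3,4,4a,5,6,7-octahydronaphthalen-2-yl]acetaldehyde (not isolated; bromide epimers) | O=C[C@@H]([C@]1(C)CC[C@@H]2C(=CCCC2(C)C)[C@H]1C)[C@H]1CCOC(=O)C1Br | intermediate
15 | (3R,3aR,7aS)-2-methoxy-3-[(1S,2R,4aS)-1,2,5,5-tetramethyl-1,2,3,4,4a,5,6,7-octahydronaphthalen-2-yl]hexahydro-7H-furo[2,3-c]pyran-7-one (anomeric mixture at C2) | COC1O[C@@H]2C(=O)OCC[C@@H]2[C@@H]1[C@]1(C)CC[C@@H]2C(=CCCC2(C)C)[C@H]1C | intermediate
16 | methyl (2S,3R,4R)-3-(2-hydroxyethyl)-5-methoxy-4-[(1S,2R,4aS)-1,2,5,5-tetramethyl-1,2,3,4,4a,5,6,7-octahydronaphthalen-2-yl]oxolane-2-carboxylate (not isolated) | COC(=O)[C@H]1OC(OC)[C@@H]([C@]2(C)CC[C@@H]3C(=CCCC3(C)C)[C@H]2C)[C@H]1CCO | intermediate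
17 | methyl (2R,3R,4R)-3-(2-hydroxyethyl)-5-methoxy-4-[(1S,2R,4aS)-1,2,5,5-tetramethyl-1,2,3,4,4a,5,6,7-octahydronaphthalen-2-yl]oxolane-2-carboxylate | COC(=O)[C@@H]1OC(OC)[C@@H]([C@]2(C)CC[C@@H]3C(=CCCC3(C)C)[C@H]2C)[C@H]1CCO | intermediate
18 | methyl (2R,3R,4R)-5-methoxy-3-(2-oxoethyl)-4-[(1S,2R,4aS)-1,2,5,5-tetramethyl-1,2,3,4,4a,5,6,7-octahydronaphthalen-2-yl]oxolane-2-carboxylate (not isolated) | COC(=O)[C@@H]1OC(OC)[C@@H]([C@]2(C)CC[C@@H]3C(=CCCC3(C)C)[C@H]2C)[C@H]1CC=O | intermediate
19 | 2-{(2R,3R,4R)-5-methoxy-2-(methoxycarbonyl)-4-[(1S,2R,4aS)-1,2,5,5-tetramethyl-1,2,3,4,4a,5,6,7-octahydronaphthalen-2-yl]oxolan-3-yl}acetic acid | COC(=O)[C@@H]1OC(OC)[C@@H]([C@]2(C)CC[C@@H]3C(=CCCC3(C)C)[C@H]2C)[C@H]1CC(=O)O | intermediate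
20 | methyl (1S,5R,6R,8R)-3-oxo-8-[(1S,2R,4aS)-1,2,5,5-tetramethyl-1,2,3,4,4a,5,6,7-octahydronaphthalen-2-yl]-2,7-dioxabicyclo[3.2.1]octane-6-carboxylate | COC(=O)[C@@H]1O[C@H]2OC(=O)C[C@@H]1[C@@H]2[C@]1(C)CC[C@@H]2C(=CCCC2(C)C)[C@H]1C | target

**Count and risks**

Total step count: 10. Longest linear sequence: 9 steps (steps 1–5 and 7–10; step 6 is a one-step branch).

Steps most likely to fail:

Step 7 (Proposed new method). The hindered enamine may add too slowly, so that the amine instead attacks the bromo lactone. Face selection by the auxiliary may be opposed by the neighbouring quaternary centre. The aldehyde α-centre may epimerise before ring closure. Fallback with known chemistry: setting out from 9, condensation with (S)-1-amino-2-(methoxymethyl)pyrrolidine gives the SAMP hydrazone F1. Its lithium azaenolate (LDA, THF, −78 °C) adds to 12 to give the hydrazone Michael adduct F2 with auxiliary control at the α-carbon. Two-phase cleavage with aqueous CuCl2 releases aldehyde 14, which is cyclised with Ag2CO3 in methanol; the route is rejoined at 15.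

Step 1. The enone is hindered next to its β-carbon, so cycloaddition under the chiral catalyst may be slow, with loss of enantiofacial and endo control. Fallback: setting out from 1 and 2, the EtAlCl2-promoted cycloaddition gives the racemic cis adduct F3. Ketalisation with (2R,3R)-butane-2,3-diol gives two diastereomeric dioxolanes; the dioxolane of the wanted enantiomer F4 is separated by chromatography and hydrolysed with dilute aqueous acid. The route is rejoined at 3.

Step 3. Enolisation may go toward the CH2 side, putting the double bond in the wrong position after step 4. Fallback: setting out from 5, acid-catalysed bromination at the more substituted α-carbon (pyridinium tribromide, AcOH) gives the ring-fusion bromo ketone F5. NaBH4 reduces it to the bromohydrin F6, and zinc dust in acetic acid effects reductive elimination, which can only give the C1–C8a alkene. The route is rejoined at 7.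

Further compounds
F1 | step 7 | (S,E)-2-(methoxymethyl)-N-{2-[(1S,2S,4aS)-1,2,5,5-tetramethyl-1,2,3,4,4a,5,6,7-octahydronaphthalen-2-yl]ethylidene}pyrrolidin-1-amine | COC[C@@H]1CCCN1/N=C/C[C@]2(C)CC[C@@H]3C(=CCCC3(C)C)[C@H]2C
F2 | step 7 | SAMP hydrazone of aldehyde 14 (bromide epimers) | COC[C@@H]1CCCN1/N=C/[C@@H]([C@]2(C)CC[C@@H]3C(=CCCC3(C)C)[C@H]2C)[C@H]4CCOC(=O)C4Br
F3 | step 1 | racemic cis adduct, 3 together with its mirror image (SMILES of the mirror image) | CC1=CC[C@H]2[C@H](C(=O)CCC2(C)C)[C@@H]1C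
F4 | step 1 | (4R,5R)-4,5-dimethyl-1,3-dioxolane ketal of 3 | CC1=CC[C@@H]2[C@@H](C3(CCC2(C)C)O[C@H](C)[C@@H](C)O3)[C@H]1C
F5 | step 3 | 8a-bromo derivative of ketone 5 (epimers at C8a) | O=S(=O)(c1ccccc1)CC[C@]1(C)CC[C@@H]2C(Br)(C(=O)CCC2(C)C)[C@H]1C
F6 | step 3 | 8a-bromo-1-hydroxy compound from F5 (epimers at C1 and C8a) | O=S(=O)(c1ccccc1)CC[C@]1(C)CC[C@@H]2C(Br)(C(O)CCC2(C)C)[C@H]1C
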